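**Plan**

1. Chain numbering: C1 = CO2H, cyclopropane = C5–C6 plus its CH2, methyl groups on C7, C11 and C15, diene C8=C9–C10=C11, alkyne C17≡C18–Br. The retrosynthesis cuts C18–Br first, then in one cut the C9–C10 single bond of the diene together with the C11–CH3 bond, giving iodoalkene 12 (C1–C9) and terminal alkyne 20 (C10–C18).
2. Enabling feature: C10=C11 is a 2-methylalk-1-enyl unit whose CH3 on C11 is cis to C9. Syn addition of CH3–metal across a C10≡C11 terminal alkyne gives exactly this, so one operation installs the methyl group, fixes the (10E) geometry and makes C9–C10.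
3. Fragment 1 (C1–C9), forward: (S)-Roche ester → (E)-allylic alcohol → Charette cyclopropanation (ring) → three-carbon Wittig and diimide (C1–C3) → Takai iodoalkene 12.
4. Fragment 2 (C10–C18), forward: (R)-citronellal. Its CHO carbon becomes alkyne carbon C17 (Ohira–Bestmann adds C18); the isopropylidene end is excised by ozonolysis and replaced by an ethynyl unit (C10, C11).
5. Union by one-pot methylalumination and Negishi coupling, then desilylation with saponification, and bromination of the alkyne last.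
6. Stereochemistry: C7 from the Roche ester; C5 and C6 from the reagent-controlled, stereospecific cyclopropanation of the (E)-alkene; C15 from citronellal; (8E) from the Takai olefination and (10E) from the syn carbometalation.

Key step: step 17

Assumption: (R)-citronellal of high enantiomeric purity is taken as the commercial material, because the remote C15 stereocenter cannot be corrected later in the route.

**Route**

Step 1
Reactants: 1 methyl (2S)-3-hydroxy-2-methylpropanoate
Product: 2 methyl (2S)-3-[(tert-butyldimethylsilyl)oxy]-2-methylpropanoate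
Conditions: t-BuMe2SiCl, imidazole, CH2Cl2, 0 °C to rt
Reagents that add atoms: tert-butyldimethylsilyl chloride, CC(C)(C)[Si](C)(C)Cl
Why: Silyl ether protection of the primary alcohol masks the future C8 carbon until ring and acid chain are in place, and the stereocenter is not touched.

Step 2
Reactants: 2 methyl (2S)-3-[(tert-butyldimethylsilyl)oxy]-2-methylpropanoate
Product: 3 (2S)-3-[(tert-butyldimethylsilyl)oxy]-2-methylpropanal
Conditions: i-Bu2AlH (1.1 equiv), CH2Cl2, −78 °C; MeOH quench, aq. potassium sodium tartrate; crude aldehyde used at once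
Reagents that add atoms: none
Why: Partial ester reduction with i-Bu2AlH at low temperature should stop at the aldehyde, and immediate use of the crude material limits enolization of the α-stereocenter.

Step 3
Reactants: 3 (2S)-3-[(tert-butyldimethylsilyl)oxy]-2-methylpropanal
Product: 4 ethyl (2E,4R)-5-[(tert-butyldimethylsilyl)oxy]-4-methylpent-2-enoate
Conditions: Ph3P=CHCO2Et, CH2Cl2, rt
Reagents that add atoms: ethyl (triphenylphosphoranylidene)acetate, CCOC(=O)C=P(c1ccccc1)(c1ccccc1)c1ccccc1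
Why: Wittig olefination with a stabilized, non-basic ylide should give the (E)-enoate without epimerizing the allylic stereocenter.

Step 4
Reactants: 4 ethyl (2E,4R)-5-[(tert-butyldimethylsilyl)oxy]-4-methylpent-2-enoate
Product: 5 (2E,4R)-5-[(tert-butyldimethylsilyl)oxy]-4-methylpent-2-en-1-ol
Conditions: i-Bu2AlH (2.2 equiv), CH2Cl2, −78 to 0 °C; aq. potassium sodium tartrate
Reagents that add atoms: none
Why: 1,2-Reduction of the enoate by i-Bu2AlH gives the (E)-allylic alcohol needed to direct the cyclopropanation, with the alkene geometry unchanged.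

Step 5
Reactants: 5 (2E,4R)-5-[(tert-butyldimethylsilyl)oxy]-4-methylpent-2-en-1-ol
Product: 6 [(1R,2S)-2-[(2R)-1-[(tert-butyldimethylsilyl)oxy]propan-2-yl]cyclopropyl]methanol
Conditions: Zn(CH2I)2·DME (from Et2Zn and CH2I2, 2.2 equiv), (4S,5S)-2-butyl-N,N,N′,N′-tetramethyl-1,3,2-dioxaborolane-4,5-dicarboxamide (1.2 equiv), CH2Cl2, −10 °C to rt; aq. NH4Cl
Reagents that add atoms: diiodomethane, ICI
Why: Charette asymmetric cyclopropanation (Simmons–Smith type): the zinc alkoxide of 5 is bound by the chiral dioxaborolane, which delivers CH2 stereospecifically to one face of the (E)-alkene, so the trans ring follows from the alkene geometry and the two new ring stereocenters from the (S,S) reagent.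

Step 6
Reactants: 6 [(1R,2S)-2-[(2R)-1-[(tert-butyldimethylsilyl)oxy]propan-2-yl]cyclopropyl]methanol
Product: 7 (1R,2S)-2-[(2R)-1-[(tert-butyldimethylsilyl)oxy]propan-2-yl]cyclopropane-1-carbaldehyde
Conditions: Dess–Martin periodinane, CH2Cl2, 0 °C to rt
Reagents that add atoms: none
Why: Dess–Martin oxidation of the primary alcohol to the aldehyde is mild enough to keep the silyl ether and the trans ring, which is also the thermodynamically preferred arrangement at the ring α-carbon.

Step 7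
Reactants: 7 (1R,2S)-2-[(2R)-1-[(tert-butyldimethylsilyl)oxy]propan-2-yl]cyclopropane-1-carbaldehyde
Product: 8 (3Z)-4-[(1S,2R)-2-[(2R)-1-[(tert-butyldimethylsilyl)oxy]propan-2-yl]cyclopropyl]but-3-enoic acid
Conditions: [Ph3P(CH2)2CO2H]Br (1.5 equiv), NaN(SiMe3)2 (3.0 equiv), THF, −78 to 0 °C, then 7, to rt; dilute HCl to pH 4 at 0 °C
Reagents that add atoms: (2-carboxyethyl)triphenylphosphonium bromide, OC(=O)CC[P+](c1ccccc1)(c1ccccc1)c1ccccc1.[Br-]
Why: Wittig olefination with the carboxylate-bearing ylide adds C1–C3 at the acid oxidation level in one operation; the alkene geometry is irrelevant because it is reduced next, and the ring stereocenters are unchanged in space (descriptors change by priority only).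

Step 8
Reactants: 8 (3Z)-4-[(1S,2R)-2-[(2R)-1-[(tert-butyldimethylsilyl)oxy]propan-2-yl]cyclopropyl]but-3-enoic acid
Product: 9 4-[(1R,2R)-2-[(2R)-1-[(tert-butyldimethylsilyl)oxy]propan-2-yl]cyclopropyl]butanoic acid
Conditions: 2-nitrobenzenesulfonyl hydrazide (excess, in portions), Et3N, CH2Cl2, rt
Reagents that add atoms: none
Why: Diimide reduction transfers H2 in a concerted syn fashion to the disubstituted alkene and so avoids the ring hydrogenolysis that a vinylcyclopropane can suffer over a heterogeneous metal catalyst.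

Step 9
Reactants: 9 4-[(1R,2R)-2-[(2R)-1-[(tert-butyldimethylsilyl)oxy]propan-2-yl]cyclopropyl]butanoic acid
Product: 10 methyl 4-[(1R,2R)-2-[(2R)-1-hydroxypropan-2-yl]cyclopropyl]butanoate
Conditions: HCl in MeOH (from catalytic AcCl), 0 °C to rt
Reagents that add atoms: methanol, CO
Why: Acidic methanolysis removes the primary silyl ether and Fischer-esterifies the acid in the same flask, and a dialkyl cyclopropane without cation-stabilizing groups should survive dilute HCl.

Step 10
Reactants: 10 methyl 4-[(1R,2R)-2-[(2R)-1-hydroxypropan-2-yl]cyclopropyl]butanoate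
Product: 11 methyl 4-[(1R,2R)-2-[(2R)-1-oxopropan-2-yl]cyclopropyl]butanoate
Conditions: Dess–Martin periodinane, CH2Cl2, 0 °C; crude aldehyde used at once
Reagents that add atoms: none
Why: Dess–Martin oxidation under non-basic conditions gives the α-branched aldehyde with minimal risk to the C7 stereocenter.

Step 11
Reactants: 11 methyl 4-[(1R,2R)-2-[(2R)-1-oxopropan-2-yl]cyclopropyl]butanoate
Product: 12 methyl 4-[(1R,2R)-2-[(2R,3E)-4-iodobut-3-en-2-yl]cyclopropyl]butanoate
Conditions: CrCl2 (6 equiv), CHI3 (2 equiv), THF/dioxane, 0 °C to rt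
Reagents that add atoms: iodoform, IC(I)I
Why: Takai olefination: the geminal dichromium species from CHI3 and divalent chromium adds to the aldehyde and eliminates to the (E)-iodoalkene under non-basic conditions that tolerate the ester and should not epimerize C7.

Step 12
Reactants: 13 (3R)-3,7-dimethyloct-6-enal [(R)-citronellal]
Product: 14 (4R)-4,8-dimethylnon-7-en-1-yne
Conditions: dimethyl (1-diazo-2-oxopropyl)phosphonate, K2CO3, MeOH, 0 °C to rt
Reagents that add atoms: dimethyl (1-diazo-2-oxopropyl)phosphonate, COP(=O)(OC)C(=[N+]=[N-])C(C)=O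
Why: Ohira–Bestmann (Seyferth–Gilbert) homologation converts the aldehyde into the terminal alkyne with one added carbon, and the β-stereocenter is not enolizable.

Step 13
Reactants: 14 (4R)-4,8-dimethylnon-7-en-1-yne
Product: 16 [(4R)-4,8-dimethylnon-7-en-1-yn-1-yl]tri(propan-2-yl)silane, via lithium acetylide 15 (not isolated)
Conditions: n-BuLi, THF, −78 °C; i-Pr3SiOTf, −78 °C to rt
Reagents that add atoms: triisopropylsilyl trifluoromethanesulfonate, CC(C)[Si](C(C)C)(C(C)C)OS(=O)(=O)C(F)(F)F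
Why: Deprotonation and C-silylation cap the C17≡C18 alkyne with a bulky group that survives acetylide base and blocks carbometalation in the key step.

Step 14
Reactants: 16 [(4R)-4,8-dimethylnon-7-en-1-yn-1-yl]tri(propan-2-yl)silane
Product: 18 (4R)-4-methyl-7-[tri(propan-2-yl)silyl]hept-6-yn-1-ol, via aldehyde 17 (not isolated)
Conditions: O3, CH2Cl2/MeOH, −78 °C (Sudan red 7B end point); then NaBH4, −78 °C to rt
Reagents that add atoms: ozone, [O-][O+]=O
Why: Ozonolysis with reductive work-up: ozone cleaves the electron-rich trisubstituted alkene much faster than the hindered silyl alkyne, and NaBH4 reduces aldehyde 17 in the same flask.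

Step 15
Reactants: 18 (4R)-4-methyl-7-[tri(propan-2-yl)silyl]hept-6-yn-1-ol
Product: 19 [(4R)-7-iodo-4-methylhept-1-yn-1-yl]tri(propan-2-yl)silane
Conditions: I2, PPh3, imidazole, CH2Cl2, 0 °C to rt
Reagents that add atoms: iodine, II
Why: Appel-type iodination converts the primary alcohol into the primary iodide by SN2 displacement of the oxyphosphonium group.

Step 16
Reactants: 19 [(4R)-7-iodo-4-methylhept-1-yn-1-yl]tri(propan-2-yl)silane
Product: 20 [(4R)-4-methylnona-1,8-diyn-1-yl]tri(propan-2-yl)silane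
Conditions: LiC≡CH·H2NCH2CH2NH2, DMSO, 0 °C to rt
Reagents that add atoms: lithium acetylide–ethylenediamine complex, [Li+].[C-]#C.NCCN
Why: SN2 alkylation of lithium acetylide by the unhindered primary iodide adds C10 and C11 as a free terminal alkyne, while the triisopropylsilyl alkyne is inert to the base.

Step 17
Reactants: 20 [(4R)-4-methylnona-1,8-diyn-1-yl]tri(propan-2-yl)silane; 12 methyl 4-[(1R,2R)-2-[(2R,3E)-4-iodobut-3-en-2-yl]cyclopropyl]butanoate
Product: 23 methyl 4-[(1R,2R)-2-[(2S,3E,5E,10R)-6,10-dimethyl-13-[tri(propan-2-yl)silyl]trideca-3,5-dien-12-yn-2-yl]cyclopropyl]butanoate, via alkenylalane 21 (not isolated), via alkenylzinc chloride 22 (not isolated)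
Conditions: Me3Al (2.5 equiv), Cp2ZrCl2 (0.25 equiv), CH2Cl2, 0 °C to rt; volatiles removed in vacuo; THF, ZnCl2 (1.0 equiv), then 12 (0.8 equiv) and Pd(PPh3)4 (5 mol %), rt
Reagents that add atoms: trimethylaluminum, C[Al](C)C
Why: Me3Al and Cp2ZrCl2 form a methylzirconocene–aluminate that adds CH3 and metal syn across the terminal alkyne of 20, CH3 to the internal carbon, and the resulting (E)-alkenylalane 21 passes through ZnCl2 (alkenylzinc 22) into a zerovalent palladium cycle of oxidative addition into the C–I bond of 12, transmetalation and reductive elimination, each with retention at the alkenyl carbons. The closest known reaction type is the one-pot zirconium-catalyzed methylalumination of a 1-alkyne followed by Negishi cross-coupling with an alkenyl iodide, here only applied to new partners. No ring is closed and no stereocenter is formed; C5, C6, C7 and C15 are not touched (the C7 descriptor changes from R to S by priority only). The (10E) geometry is set by the syn addition and the (8E) geometry is carried over from 12. The step needs chemoselectivity between the two alkynes of 20, secured by the triisopropylsilyl cap; regioselectivity, secured by the terminal alkyne (metal to the unsubstituted carbon); and survival of the methyl ester, secured by removing excess Me3Al before 12 is added and by coupling at room temperature.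

Step 18
Reactants: 23 methyl 4-[(1R,2R)-2-[(2S,3E,5E,10R)-6,10-dimethyl-13-[tri(propan-2-yl)silyl]trideca-3,5-dien-12-yn-2-yl]cyclopropyl]butanoate
Product: 25 4-[(1R,2R)-2-[(2S,3E,5E,10R)-6,10-dimethyltrideca-3,5-dien-12-yn-2-yl]cyclopropyl]butanoic acid, via terminal alkyne ester 24 (not isolated)
Conditions: Bu4NF (1.5 equiv), THF, 0 °C to rt; then LiOH·H2O (5 equiv), MeOH/H2O, rt; dilute HCl to pH 3
Reagents that add atoms: lithium hydroxide, [Li+].[OH-]
Why: Fluoride-induced C–Si cleavage followed by saponification in the same flask unveils the terminal alkyne and the acid without touching the diene or the ring.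

Step 19
Reactants: 25 4-[(1R,2R)-2-[(2S,3E,5E,10R)-6,10-dimethyltrideca-3,5-dien-12-yn-2-yl]cyclopropyl]butanoic acid
Product: 26 4-[(1R,2R)-2-[(2S,3E,5E,10R)-13-bromo-6,10-dimethyltrideca-3,5-dien-12-yn-2-yl]cyclopropyl]butanoic acid
Conditions: N-bromosuccinimide (1.1 equiv), AgNO3 (0.1 equiv), acetone, rt, dark
Reagents that add atoms: N-bromosuccinimide, O=C1CCC(=O)N1Br
Why: Silver-catalyzed electrophilic bromination of a terminal alkyne: silver activation of the C–H bond should make the alkyne react with the bromine donor faster than the diene, and placing the sensitive C(sp)–Br bond last keeps it away from palladium and strong base.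

**Compound list**

1 | methyl (2S)-3-hydroxy-2-methylpropanoate | COC(=O)[C@@H](C)CO | starting material
2 | methyl (2S)-3-[(tert-butyldimethylsilyl)oxy]-2-methylpropanoate | COC(=O)[C@@H](C)CO[Si](C)(C)C(C)(C)C | intermediate
3 | (2S)-3-[(tert-butyldimethylsilyl)oxy]-2-methylpropanal | O=C[C@@H](C)CO[Si](C)(C)C(C)(C)C | intermediate
4 | ethyl (2E,4R)-5-[(tert-butyldimethylsilyl)oxy]-4-methylpent-2-enoate | CCOC(=O)/C=C/[C@@H](C)CO[Si](C)(C)C(C)(C)C | intermediate
5 | (2E,4R)-5-[(tert-butyldimethylsilyl)oxy]-4-methylpent-2-en-1-ol | OC/C=C/[C@@H](C)CO[Si](C)(C)C(C)(C)C | intermediate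
6 | [(1R,2S)-2-[(2R)-1-[(tert-butyldimethylsilyl)oxy]propan-2-yl]cyclopropyl]methanol | CC(C)(C)[Si](C)(C)OC[C@H](C)[C@@H]1C[C@H]1CO | intermediate
7 | (1R,2S)-2-[(2R)-1-[(tert-butyldimethylsilyl)oxy]propan-2-yl]cyclopropane-1-carbaldehyde | CC(C)(C)[Si](C)(C)OC[C@H](C)[C@@H]1C[C@H]1C=O | intermediate
8 | (3Z)-4-[(1S,2R)-2-[(2R)-1-[(tert-butyldimethylsilyl)oxy]propan-2-yl]cyclopropyl]but-3-enoic acid | CC(C)(C)[Si](C)(C)OC[C@H](C)[C@@H]1C[C@H]1/C=C\CC(=O)O | intermediate
9 | 4-[(1R,2R)-2-[(2R)-1-[(tert-butyldimethylsilyl)oxy]propan-2-yl]cyclopropyl]butanoic acid | CC(C)(C)[Si](C)(C)OC[C@H](C)[C@@H]1C[C@H]1CCCC(=O)O | intermediate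
10 | methyl 4-[(1R,2R)-2-[(2R)-1-hydroxypropan-2-yl]cyclopropyl]butanoate | OC[C@H](C)[C@@H]1C[C@H]1CCCC(=O)OC | intermediate
11 | methyl 4-[(1R,2R)-2-[(2R)-1-oxopropan-2-yl]cyclopropyl]butanoate | O=C[C@H](C)[C@@H]1C[C@H]1CCCC(=O)OC | intermediate
12 | methyl 4-[(1R,2R)-2-[(2R,3E)-4-iodobut-3-en-2-yl]cyclopropyl]butanoate | I/C=C/[C@H](C)[C@@H]1C[C@H]1CCCC(=O)OC | intermediate
13 | (3R)-3,7-dimethyloct-6-enal [(R)-citronellal] | C[C@H](CCC=C(C)C)CC=O | starting material
14 | (4R)-4,8-dimethylnon-7-en-1-yne | C[C@H](CCC=C(C)C)CC#C | intermediate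
15 | lithium (4R)-4,8-dimethylnon-7-en-1-yn-1-ide (lithium acetylide of 14) | C[C@H](CCC=C(C)C)CC#C[Li] | intermediate
16 | [(4R)-4,8-dimethylnon-7-en-1-yn-1-yl]tri(propan-2-yl)silane | C[C@H](CCC=C(C)C)CC#C[Si](C(C)C)(C(C)C)C(C)C | intermediate
17 | (4R)-4-methyl-7-[tri(propan-2-yl)silyl]hept-6-ynal | C[C@H](CCC=O)CC#C[Si](C(C)C)(C(C)C)C(C)C | intermediate
18 | (4R)-4-methyl-7-[tri(propan-2-yl)silyl]hept-6-yn-1-ol | C[C@H](CCCO)CC#C[Si](C(C)C)(C(C)C)C(C)C | intermediate
19 | [(4R)-7-iodo-4-methylhept-1-yn-1-yl]tri(propan-2-yl)silane | C[C@H](CCCI)CC#C[Si](C(C)C)(C(C)C)C(C)C | intermediate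
20 | [(4R)-4-methylnona-1,8-diyn-1-yl]tri(propan-2-yl)silane | C[C@H](CCCC#C)CC#C[Si](C(C)C)(C(C)C)C(C)C | intermediate
21 | [(1E,6R)-2,6-dimethyl-9-[tri(propan-2-yl)silyl]non-1-en-8-yn-1-yl]dimethylalumane | C[Al](C)/C=C(\C)CCC[C@@H](C)CC#C[Si](C(C)C)(C(C)C)C(C)C | intermediate
22 | chloro[(1E,6R)-2,6-dimethyl-9-[tri(propan-2-yl)silyl]non-1-en-8-yn-1-yl]zinc | Cl[Zn]/C=C(\C)CCC[C@@H](C)CC#C[Si](C(C)C)(C(C)C)C(C)C | intermediate
23 | methyl 4-[(1R,2R)-2-[(2S,3E,5E,10R)-6,10-dimethyl-13-[tri(propan-2-yl)silyl]trideca-3,5-dien-12-yn-2-yl]cyclopropyl]butanoate | C/C(=C\C=C\[C@H](C)[C@@H]1C[C@H]1CCCC(=O)OC)CCC[C@@H](C)CC#C[Si](C(C)C)(C(C)C)C(C)C | intermediate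
24 | methyl 4-[(1R,2R)-2-[(2S,3E,5E,10R)-6,10-dimethyltrideca-3,5-dien-12-yn-2-yl]cyclopropyl]butanoate | C/C(=C\C=C\[C@H](C)[C@@H]1C[C@H]1CCCC(=O)OC)CCC[C@@H](C)CC#C | intermediate
25 | 4-[(1R,2R)-2-[(2S,3E,5E,10R)-6,10-dimethyltrideca-3,5-dien-12-yn-2-yl]cyclopropyl]butanoic acid | C/C(=C\C=C\[C@H](C)[C@@H]1C[C@H]1CCCC(=O)O)CCC[C@@H](C)CC#C | intermediate
26 | 4-[(1R,2R)-2-[(2S,3E,5E,10R)-13-bromo-6,10-dimethyltrideca-3,5-dien-12-yn-2-yl]cyclopropyl]butanoic acid | C/C(=C\C=C\[C@H](C)[C@@H]1C[C@H]1CCCC(=O)O)CCC[C@@H](C)CC#CBr | target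

**Step count and risks**

Total steps: 19. Longest linear sequence: 14 (steps 1–11, then 17–19); steps 12–16 form the second branch.

Steps most likely to fail:

Step 17. The process at risk is slow or regio-unselective methylalumination, together with attack of residual methylaluminum species on the methyl ester or protonolysis of the alkenylmetal before coupling, so that 12 is consumed unproductively. The fallback separates the two events and couples through boron with reversed polarity. It sets out from 20 and 11. From 20, Cp2ZrCl2/Me3Al followed by I2 should give [(4R,8E)-9-iodo-4,8-dimethylnon-8-en-1-yn-1-yl]tri(propan-2-yl)silane F1. From 11, CrCl2/LiI with Cl2CHB(pin) should give methyl 4-[(1R,2R)-2-[(2S,3E)-4-(4,4,5,5-tetramethyl-1,3,2-dioxaborolan-2-yl)but-3-en-2-yl]cyclopropyl]butanoate F2. Suzuki–Miyaura coupling of F1 and F2 (Pd(PPh3)4, aqueous K3PO4, THF) comes back to the route at 23.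

Step 19. The process at risk is electrophilic attack of the bromine donor on the electron-rich conjugated diene, or capture of a bromonium species by the free acid, in competition with bromination of the silver-activated alkyne. The fallback makes the C(sp)–Br bond by elimination instead, with C17 carried as a protected alcohol. It sets out from 13: NaBH4 should give (3R)-3,7-dimethyloct-6-en-1-ol F3, and t-BuPh2SiCl/imidazole should give tert-butyl{[(3R)-3,7-dimethyloct-6-en-1-yl]oxy}diphenylsilane F4. Ozonolysis with NaBH4 work-up should give (4R)-6-[(tert-butyldiphenylsilyl)oxy]-4-methylhexan-1-ol F5, I2/PPh3/imidazole should give tert-butyl{[(3R)-6-iodo-3-methylhexyl]oxy}diphenylsilane F6, and LiC≡CH·H2NCH2CH2NH2 in DMSO should give tert-butyl{[(3R)-3-methyloct-7-yn-1-yl]oxy}diphenylsilane F7. Coupling of F7 with 12 under the conditions of step 17 should give methyl 4-[(1R,2R)-2-[(2S,3E,5E,10R)-12-[(tert-butyldiphenylsilyl)oxy]-6,10-dimethyldodeca-3,5-dien-2-yl]cyclopropyl]butanoate F8. Bu4NF should give methyl 4-[(1R,2R)-2-[(2S,3E,5E,10R)-12-hydroxy-6,10-dimethyldodeca-3,5-dien-2-yl]cyclopropyl]butanoate F9, and Dess–Martin oxidation should give methyl 4-[(1R,2R)-2-[(2S,3E,5E,10R)-6,10-dimethyl-12-oxododeca-3,5-dien-2-yl]cyclopropyl]butanoate F10. CBr4/PPh3 should give methyl 4-[(1R,2R)-2-[(2S,3E,5E,10R)-13,13-dibromo-6,10-dimethyltrideca-3,5,12-trien-2-yl]cyclopropyl]butanoate F11, and dehydrobromination with Bu4NF·3H2O in DMF should give methyl 4-[(1R,2R)-2-[(2S,3E,5E,10R)-13-bromo-6,10-dimethyltrideca-3,5-dien-12-yn-2-yl]cyclopropyl]butanoate F12. Hydrolysis of F12 with LiOH comes back to the route at 26.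

Step 7. The process at risk is fragmentation of the β-carboxylate ylide (loss of Ph3P to give acrylate) and base-induced loss of aldehyde 7 before olefination. The fallback brings in C1–C3 at the alcohol oxidation level, where the ylide cannot fragment. It sets out from 7: Wittig reaction with the ylide from [3-[(4-methoxyphenyl)methoxy]propyl]triphenylphosphonium bromide and NaN(SiMe3)2 should give tert-butyl{[(2R)-2-[(1R,2S)-2-[(1Z)-4-[(4-methoxyphenyl)methoxy]but-1-en-1-yl]cyclopropyl]propyl]oxy}dimethylsilane F13. Diimide reduction should give tert-butyl{[(2R)-2-[(1R,2R)-2-[4-[(4-methoxyphenyl)methoxy]butyl]cyclopropyl]propyl]oxy}dimethylsilane F14, and DDQ should give 4-[(1R,2R)-2-[(2R)-1-[(tert-butyldimethylsilyl)oxy]propan-2-yl]cyclopropyl]butan-1-ol F15. Oxidation of F15 with TEMPO/PhI(OAc)2 in MeCN/H2O comes back to the route at 9.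

**Further compounds**

F1 | step 17 | [(4R,8E)-9-iodo-4,8-dimethylnon-8-en-1-yn-1-yl]tri(propan-2-yl)silane | I/C=C(\C)CCC[C@@H](C)CC#C[Si](C(C)C)(C(C)C)C(C)C
F2 | step 17 | methyl 4-[(1R,2R)-2-[(2S,3E)-4-(4,4,5,5-tetramethyl-1,3,2-dioxaborolan-2-yl)but-3-en-2-yl]cyclopropyl]butanoate | CC1(C)OB(/C=C/[C@H](C)[C@@H]2C[C@H]2CCCC(=O)OC)OC1(C)C
F3 | step 19 | (3R)-3,7-dimethyloct-6-en-1-ol | C[C@H](CCC=C(C)C)CCO
F4 | step 19 | tert-butyl{[(3R)-3,7-dimethyloct-6-en-1-yl]oxy}diphenylsilane | C[C@H](CCC=C(C)C)CCO[Si](c1ccccc1)(c1ccccc1)C(C)(C)C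
F5 | step 19 | (4R)-6-[(tert-butyldiphenylsilyl)oxy]-4-methylhexan-1-ol | C[C@H](CCCO)CCO[Si](c1ccccc1)(c1ccccc1)C(C)(C)C
F6 | step 19 | tert-butyl{[(3R)-6-iodo-3-methylhexyl]oxy}diphenylsilane | C[C@H](CCCI)CCO[Si](c1ccccc1)(c1ccccc1)C(C)(C)C
F7 | step 19 | tert-butyl{[(3R)-3-methyloct-7-yn-1-yl]oxy}diphenylsilane | C[C@H](CCCC#C)CCO[Si](c1ccccc1)(c1ccccc1)C(C)(C)C
F8 | step 19 | methyl 4-[(1R,2R)-2-[(2S,3E,5E,10R)-12-[(tert-butyldiphenylsilyl)oxy]-6,10-dimethyldodeca-3,5-dien-2-yl]cyclopropyl]butanoate | C/C(=C\C=C\[C@H](C)[C@@H]1C[C@H]1CCCC(=O)OC)CCC[C@@H](C)CCO[Si](c1ccccc1)(c1ccccc1)C(C)(C)C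
F9 | step 19 | methyl 4-[(1R,2R)-2-[(2S,3E,5E,10R)-12-hydroxy-6,10-dimethyldodeca-3,5-dien-2-yl]cyclopropyl]butanoate | C/C(=C\C=C\[C@H](C)[C@@H]1C[C@H]1CCCC(=O)OC)CCC[C@@H](C)CCO
F10 | step 19 | methyl 4-[(1R,2R)-2-[(2S,3E,5E,10R)-6,10-dimethyl-12-oxododeca-3,5-dien-2-yl]cyclopropyl]butanoate | C/C(=C\C=C\[C@H](C)[C@@H]1C[C@H]1CCCC(=O)OC)CCC[C@@H](C)CC=O
F11 | step 19 | methyl 4-[(1R,2R)-2-[(2S,3E,5E,10R)-13,13-dibromo-6,10-dimethyltrideca-3,5,12-trien-2-yl]cyclopropyl]butanoate | C/C(=C\C=C\[C@H](C)[C@@H]1C[C@H]1CCCC(=O)OC)CCC[C@@H](C)CC=C(Br)Br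
F12 | step 19 | methyl 4-[(1R,2R)-2-[(2S,3E,5E,10R)-13-bromo-6,10-dimethyltrideca-3,5-dien-12-yn-2-yl]cyclopropyl]butanoate | C/C(=C\C=C\[C@H](C)[C@@H]1C[C@H]1CCCC(=O)OC)CCC[C@@H](C)CC#CBr
F13 | step 7 | tert-butyl{[(2R)-2-[(1R,2S)-2-[(1Z)-4-[(4-methoxyphenyl)methoxy]but-1-en-1-yl]cyclopropyl]propyl]oxy}dimethylsilane | CC(C)(C)[Si](C)(C)OC[C@H](C)[C@@H]1C[C@H]1/C=C\CCOCc1ccc(OC)cc1
F14 | step 7 | tert-butyl{[(2R)-2-[(1R,2R)-2-[4-[(4-methoxyphenyl)methoxy]butyl]cyclopropyl]propyl]oxy}dimethylsilane | CC(C)(C)[Si](C)(C)OC[C@H](C)[C@@H]1C[C@H]1CCCCOCc1ccc(OC)cc1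
F15 | step 7 | 4-[(1R,2R)-2-[(2R)-1-[(tert-butyldimethylsilyl)oxy]propan-2-yl]cyclopropyl]butan-1-ol | CC(C)(C)[Si](C)(C)OC[C@H](C)[C@@H]1C[C@H]1CCCCO
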